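Plan
1. The retrosynthesis first cuts the ring O–C5 bond of the oxolane together with the exocyclic C–Br bond. Ring O and Br are vicinal and anti across C5–C(Br), and in the open chain the ring oxygen is a tertiary hydroxyl four atoms from that carbon, so the oxolane is the 5-exo bromoetherification product of the linalool-type dienol 13. The CH2Cl group on the bromine-bearing carbon lowers its cation-stabilising power and steers closure to the five-membered ring.
2. Further cuts: the C–Cl bond of the CH2Cl group (from an allylic alcohol), the bromovinyl C=C (Takai olefination of an aldehyde), the ring C3–Cl bond (chloride opening of a 2,3-epoxy alcohol) and the chain C4–C5 bond (alkenylmagnesium plus allylic chloride).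
3. Forward: the chain is joined first from isoprene monoxide, propargyl alcohol and a methyl Grignard reagent; epoxide, chlorohydrin, bromovinyl group and allylic chloride follow; the only ring, the oxolane, arises last.
4. Stereochemistry: ring C2/C3 come from Sharpless epoxidation of a (Z)-allylic alcohol and inversion by chloride. The (Z)- and (E)-alkenes come from anti-carbomagnesiation and SN2' epoxide opening, and the (E)-bromovinyl group from the Takai reaction. Ring C5 and the C–Br centre come from anti addition to the (E)-alkene on the face set by the ring C3 chlorine.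

Key step: step 10

Remark: atom numbers C1–C8 below are those of the open-chain octadienol 13 (C1 = CHBr, C3 = carbinol carbon, C4 = CHCl, C6=C7 = trisubstituted alkene, C8 = CH2Cl). Racemic 1 suffices because its stereocentre is lost in step 1.

Step 1
Reactants: 1 2-methyl-2-vinyloxirane (isoprene monoxide, racemic)
Product: 2 (2E)-4-chloro-2-methylbut-2-en-1-ol
Conditions: TiCl4, CH2Cl2, −90 °C; aq HCl work-up
Reagents that add atoms: titanium tetrachloride, Cl[Ti](Cl)(Cl)Cl
Why: Lewis-acid activation of the vinyl oxirane and delivery of chloride to the vinyl terminus (SN2' opening of a vinyl epoxide) should give the primary allylic chloride with the (E)-trisubstituted alkene.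

Step 2
Reactants: 2 (2E)-4-chloro-2-methylbut-2-en-1-ol
Product: 3 tert-butyl{[(2E)-4-chloro-2-methylbut-2-en-1-yl]oxy}dimethylsilane
Conditions: TBSCl, imidazole, CH2Cl2, 0 °C
Reagents that add atoms: tert-butyldimethylsilyl chloride, CC(C)(C)[Si](C)(C)Cl
Why: Standard silylation of a primary alcohol masks the future C8 oxygen so that only one allylic alcohol is present for the later Sharpless epoxidation and no allylic halide is present in the chromium step.

Step 3
Reactants: 4 prop-2-yn-1-ol (propargyl alcohol); 3 tert-butyl{[(2E)-4-chloro-2-methylbut-2-en-1-yl]oxy}dimethylsilane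
Product: 6 (2Z,5E)-7-[(tert-butyldimethylsilyl)oxy]-2,6-dimethylhepta-2,5-dien-1-ol, via alkenylmagnesium alkoxide 5 (not isolated)
Conditions: MeMgBr (2.2 equiv), CuI (10 mol%), THF, −10 °C to rt; then 3, −30 °C to rt; aq NH4Cl
Reagents that add atoms: methylmagnesium bromide, C[Mg]Br
Why: Hydroxyl-directed, copper-catalysed anti-carbomagnesiation of the propargylic alkoxide places the methyl group on the internal carbon and magnesium cis to CH2O in a five-membered chelate, which fixes the (Z)-alkene, and copper-catalysed allylic substitution at the unhindered CH2Cl terminus of 3 should then form the C4–C5 bond with both alkene geometries retained.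

Step 4
Reactants: 6 (2Z,5E)-7-[(tert-butyldimethylsilyl)oxy]-2,6-dimethylhepta-2,5-dien-1-ol
Product: 7 [(2S,3R)-3-{(2E)-4-[(tert-butyldimethylsilyl)oxy]-3-methylbut-2-en-1-yl}-2-methyloxiran-2-yl]methanol
Conditions: Ti(OiPr)4 (10 mol%), L-(+)-diethyl tartrate (12 mol%), t-BuOOH, 4 Å molecular sieves, CH2Cl2, −20 °C
Reagents that add atoms: tert-butyl hydroperoxide, CC(C)(C)OO
Why: Sharpless asymmetric epoxidation acts only on the free allylic alcohol, and with L-(+)-tartrate the oxygen should be delivered to the face that gives the (2S,3R)-epoxide, which sets the future C3 and prepares C4 for inversion.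

Step 5
Reactants: 7 [(2S,3R)-3-{(2E)-4-[(tert-butyldimethylsilyl)oxy]-3-methylbut-2-en-1-yl}-2-methyloxiran-2-yl]methanol
Product: 8 (2S,3S,5E)-7-[(tert-butyldimethylsilyl)oxy]-3-chloro-2,6-dimethylhept-5-ene-1,2-diol
Conditions: ClTi(OiPr)3, CH2Cl2, 0 °C to rt; aq tartaric acid work-up
Reagents that add atoms: chlorotitanium triisopropoxide, CC(C)O[Ti](Cl)(OC(C)C)OC(C)C
Why: Titanium bound to the primary alkoxide activates the epoxide and delivers chloride to the distal secondary carbon (hydroxyl-directed C3-selective opening of a 2,3-epoxy alcohol), the quaternary carbon being closed to backside attack, so the C–Cl centre forms by SN2 inversion and the tertiary carbinol keeps its configuration.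

Step 6
Reactants: 8 (2S,3S,5E)-7-[(tert-butyldimethylsilyl)oxy]-3-chloro-2,6-dimethylhept-5-ene-1,2-diol
Product: 9 (2S,3S,5E)-7-[(tert-butyldimethylsilyl)oxy]-3-chloro-2-hydroxy-2,6-dimethylhept-5-enal
Conditions: (COCl)2, DMSO, CH2Cl2, −78 °C; Et3N, −78 to −30 °C
Reagents that add atoms: none
Why: Swern oxidation converts the primary alcohol without glycol cleavage, the tertiary hydroxyl cannot be oxidised, and the quaternary α-carbon excludes epimerisation or elimination of the β-chloride.

Step 7
Reactants: 9 (2S,3S,5E)-7-[(tert-butyldimethylsilyl)oxy]-3-chloro-2-hydroxy-2,6-dimethylhept-5-enal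
Product: 10 (1E,3S,4S,6E)-1-bromo-8-[(tert-butyldimethylsilyl)oxy]-4-chloro-3,7-dimethylocta-1,6-dien-3-ol
Conditions: CrBr2 (from CrBr3 and LiAlH4), CHBr3, THF, rt to 50 °C
Reagents that add atoms: bromoform, BrC(Br)Br
Why: Takai olefination through a geminal dichromium species should give the (E)-vinyl bromide, the use of divalent chromium bromide avoids bromide/chloride exchange, and the alkyl chloride, silyl ether and free tertiary hydroxyl are inert to the weakly basic chromium reagent.

Step 8
Reactants: 10 (1E,3S,4S,6E)-1-bromo-8-[(tert-butyldimethylsilyl)oxy]-4-chloro-3,7-dimethylocta-1,6-dien-3-ol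
Product: 11 (2E,5S,6S,7E)-8-bromo-5-chloro-2,6-dimethylocta-2,7-diene-1,6-diol
Conditions: HF·pyridine, pyridine, THF, 0 °C to rt
Reagents that add atoms: none
Why: Fluoride-mediated cleavage of the primary silyl ether under buffered, non-basic conditions frees the allylic alcohol without closing the chlorohydrin to an epoxide.

Step 9
Reactants: 11 (2E,5S,6S,7E)-8-bromo-5-chloro-2,6-dimethylocta-2,7-diene-1,6-diol
Product: 13 (1E,3S,4S,6E)-1-bromo-4,8-dichloro-3,7-dimethylocta-1,6-dien-3-ol, via allylic mesylate 12 (not isolated)
Conditions: MsCl, 2,4,6-collidine, LiCl, DMF, 0 °C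
Reagents that add atoms: lithium chloride, [Li+].[Cl-]; methanesulfonyl chloride, CS(=O)(=O)Cl (its atoms remain only in 12)
Why: Only the primary allylic hydroxyl is mesylated (the tertiary one is too hindered), and direct SN2 displacement by chloride should give the allylic chloride without transposition or loss of the (E)-geometry.

Step 10
Reactants: 13 (1E,3S,4S,6E)-1-bromo-4,8-dichloro-3,7-dimethylocta-1,6-dien-3-ol
Product: 14 (2S,3S,5S)-5-[(2S)-2-bromo-1-chloropropan-2-yl]-2-[(E)-2-bromoethenyl]-3-chloro-2-methyloxolane
Conditions: 2,4,4,6-tetrabromocyclohexa-2,5-dienone (TBCO), CH2Cl2, −40 to 0 °C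
Reagents that add atoms: 2,4,4,6-tetrabromocyclohexa-2,5-dienone, BrC1=CC(Br)(Br)C=C(Br)C1=O
Why: TBCO transfers Br+ to the C6=C7 alkene to give a bromiranium ion, which the C3 hydroxyl opens at C6 anti to bromine, and the proton is taken up by tribromophenoxide. The closest known reaction type is the bromoetherification of bishomoallylic tertiary terpene alcohols of the linalool class. The oxolane closes in the 5-exo mode, with C7 and its new C–Br bond left outside the ring. The C7 centre is tied to C6 by stereospecific anti addition across the (E)-alkene, and the C6 centre is set by the alkene face: in the envelope transition state the C4 chlorine and the C6 substituent should both lie pseudo-equatorial, giving the 3,5-cis oxolane, while allylic 1,3-strain from the C7 methyl group cis to C5 limits the reactive conformers. The step needs 5-exo rather than 6-endo opening, which the CH2Cl group secures by withdrawing electron density from C7 and weakening the Markovnikov pull toward the oxane. It also needs selectivity between the two alkenes, which the bromine on C1 secures by deactivating the vinyl group.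

Compound list

1 | 2-methyl-2-vinyloxirane (racemic) | CC1(C=C)CO1 | starting material
2 | (2E)-4-chloro-2-methylbut-2-en-1-ol | OC/C(C)=C/CCl | intermediate
3 | tert-butyl{[(2E)-4-chloro-2-methylbut-2-en-1-yl]oxy}dimethylsilane | CC(C)(C)[Si](C)(C)OC/C(C)=C/CCl | intermediate
4 | prop-2-yn-1-ol | C#CCO | starting material
5 | (Z)-bromo{3-[(bromomagnesio)oxy]-2-methylprop-1-en-1-yl}magnesium (chelated alkenylmagnesium alkoxide, not isolated) | Br[Mg]/C=C(/C)CO[Mg]Br | intermediate
6 | (2Z,5E)-7-[(tert-butyldimethylsilyl)oxy]-2,6-dimethylhepta-2,5-dien-1-ol | OC/C(C)=C\C/C=C(\C)CO[Si](C)(C)C(C)(C)C | intermediate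
7 | [(2S,3R)-3-{(2E)-4-[(tert-butyldimethylsilyl)oxy]-3-methylbut-2-en-1-yl}-2-methyloxiran-2-yl]methanol | OC[C@]1(C)O[C@@H]1C/C=C(\C)CO[Si](C)(C)C(C)(C)C | intermediate
8 | (2S,3S,5E)-7-[(tert-butyldimethylsilyl)oxy]-3-chloro-2,6-dimethylhept-5-ene-1,2-diol | OC[C@](C)(O)[C@@H](Cl)C/C=C(\C)CO[Si](C)(C)C(C)(C)C | intermediate
9 | (2S,3S,5E)-7-[(tert-butyldimethylsilyl)oxy]-3-chloro-2-hydroxy-2,6-dimethylhept-5-enal | O=C[C@](C)(O)[C@@H](Cl)C/C=C(\C)CO[Si](C)(C)C(C)(C)C | intermediate
10 | (1E,3S,4S,6E)-1-bromo-8-[(tert-butyldimethylsilyl)oxy]-4-chloro-3,7-dimethylocta-1,6-dien-3-ol | Br/C=C/[C@](C)(O)[C@@H](Cl)C/C=C(\C)CO[Si](C)(C)C(C)(C)C | intermediate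
11 | (2E,5S,6S,7E)-8-bromo-5-chloro-2,6-dimethylocta-2,7-diene-1,6-diol | Br/C=C/[C@](C)(O)[C@@H](Cl)C/C=C(\C)CO | intermediate
12 | (2E,5S,6S,7E)-8-bromo-5-chloro-6-hydroxy-2,6-dimethylocta-2,7-dien-1-yl methanesulfonate (not isolated) | Br/C=C/[C@](C)(O)[C@@H](Cl)C/C=C(\C)COS(C)(=O)=O | intermediate
13 | (1E,3S,4S,6E)-1-bromo-4,8-dichloro-3,7-dimethylocta-1,6-dien-3-ol | Br/C=C/[C@](C)(O)[C@@H](Cl)C/C=C(\C)CCl | intermediate
14 | (2S,3S,5S)-5-[(2S)-2-bromo-1-chloropropan-2-yl]-2-[(E)-2-bromoethenyl]-3-chloro-2-methyloxolane | C[C@@](Br)(CCl)[C@@H]1C[C@H](Cl)[C@](C)(/C=C/Br)O1 | target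

Summary

Total steps: 10. Longest linear sequence: 10 steps (1 to 14).

The three steps most likely to fail are, in order of risk, the bromoetherification, the chloride opening of the epoxide and the carbomagnesiation–allylation.

At step 10, the hydroxyl may open the bromiranium ion at C7 (6-endo closure to an oxane), or bromine may be delivered to the other alkene face, giving the 3,5-trans ring. In the fallback, stereocontrol is moved from the substrate to the reagent. Dienol 13 is cyclised with N-bromosuccinimide under a chiral bromine carrier (a C2-symmetric selenide or sulfide Lewis base, or a BINOL-derived phosphoric acid, toluene, low temperature), and both catalyst enantiomers are tried to find the matched pair. A Lewis-base-bound bromiranium ion opens in a more SN2-like way, which should also favour attack at the less substituted C6. The fallback sets out from 13 and returns to the route at 14; it makes no new compound, hence the entry F0.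

At step 5, chloride may enter at the quaternary epoxide carbon, or the epoxide may migrate along the hydroxyl before opening, giving regioisomeric chlorohydrins. The fallback replaces chelation control by electronic control from a carbonyl group, which suppresses cationic character at the quaternary carbon and rules out epoxide migration. It sets out from 7 and returns to the route at 8.
- Oxidation of 7 (TEMPO, PhI(OAc)2, MeCN–water) would give (2R,3R)-3-{(2E)-4-[(tert-butyldimethylsilyl)oxy]-3-methylbut-2-en-1-yl}-2-methyloxirane-2-carboxylic acid F1.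
- Esterification (Me3SiCHN2, MeOH–toluene) would give methyl (2R,3R)-3-{(2E)-4-[(tert-butyldimethylsilyl)oxy]-3-methylbut-2-en-1-yl}-2-methyloxirane-2-carboxylate F2.
- LiCl/AcOH in THF should open this glycidate at the carbon remote from the ester with inversion, giving methyl (2S,3S,5E)-7-[(tert-butyldimethylsilyl)oxy]-3-chloro-2-hydroxy-2,6-dimethylhept-5-enoate F3.
- Reduction with i-Bu2AlH (CH2Cl2, −78 to 0 °C) then gives diol 8.

At step 3, surplus MeMgBr may transfer methyl to the allylic chloride, the alkenylmagnesium species may be captured incompletely, or attack may occur at the substituted allyl terminus. The fallback is a two-stage coupling through tin and palladium; it sets out from 5, made as before from 4, and returns to the route at 6. Intermediate 5 is quenched with Bu3SnCl to give (2Z)-2-methyl-3-(tributylstannyl)prop-2-en-1-ol F4, which is isolated. A Stille coupling with 3 (Pd2(dba)3 as the zerovalent palladium source, tri(2-furyl)phosphine, THF, 50 °C) should join the unhindered allyl terminus with retention of both alkene geometries and gives 6.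

Further compounds

F0 | step 10 | none | none
F1 | step 5 | (2R,3R)-3-{(2E)-4-[(tert-butyldimethylsilyl)oxy]-3-methylbut-2-en-1-yl}-2-methyloxirane-2-carboxylic acid | OC(=O)[C@]1(C)O[C@@H]1C/C=C(\C)CO[Si](C)(C)C(C)(C)C
F2 | step 5 | methyl (2R,3R)-3-{(2E)-4-[(tert-butyldimethylsilyl)oxy]-3-methylbut-2-en-1-yl}-2-methyloxirane-2-carboxylate | COC(=O)[C@]1(C)O[C@@H]1C/C=C(\C)CO[Si](C)(C)C(C)(C)C
F3 | step 5 | methyl (2S,3S,5E)-7-[(tert-butyldimethylsilyl)oxy]-3-chloro-2-hydroxy-2,6-dimethylhept-5-enoate | COC(=O)[C@](C)(O)[C@@H](Cl)C/C=C(\C)CO[Si](C)(C)C(C)(C)C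
F4 | step 3 | (2Z)-2-methyl-3-(tributylstannyl)prop-2-en-1-ol | CCCC[Sn](CCCC)(CCCC)/C=C(/C)CO
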